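Amounts first: in the ochre flask, charged with 2 M of starting material and 2 M of other conformer, the readings at 30.0 h add up to 81.9% of the charge as target and isomer of the product together.

| flask | starting material | other conformer | remark | time |
|---|---|---|---|---|
| ochre | 2 M | 2 M | the very flask that is asked about, followed so far |  |
| flask | 2.0 M | 2.00 M |  | 15 d |

ochre run (percent of the starting material and other conformer together charged)

| time / h | target / % | isomer of the product / % |
|---|---|---|
| 4.00 | 13.1 | 8.5 |
| 8.00 | 23.3 | 15.0 |
| 12.0 | 34.9 | 18.2 |
| 15.0 | 37.0 | 21.3 |
| 20.0 | 43.7 | 25.7 |
| 25.0 | 49.8 | 28.3 |
| 30.0 | 53.1 | 28.8 |

(each reading ± 1 percentage point)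

- ratio of target to isomer of the product at 40 min
- ratio of target to isomer of the product at 15 h
- ratio of target to isomer of the product at 15 d
- which of target and isomer of the product there is more of at 15 d

From these readings I carry one number, the split: all target readings summed, divided by all isomer readings summed, which is 1.75. I take it as the ratio in which the two products form, the ratio of kinetic control. My own reckoning therefore puts [target]/[isomer of the product] at 1.75 at each asked time, with target ahead.

The forecast differs: 1.55, 1.72 and 2.3, with target ahead, on the ground that “Nothing shows the ratio falling”.

The flask gives 1.72, 1.76 and 1.60, with target ahead, and at 15.0 d it holds 61.5% target and 38.5% isomer of the product. That final ratio is lower than both the forecast and my reckoning.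

    starting material ⇌ other conformer (K = 0.800, k = 5.50 h⁻¹)
    starting material → target (k = 0.0680 h⁻¹)
    other conformer → isomer of the product (k = 0.0480 h⁻¹)
    target ⇌ isomer of the product (K = 0.660, k = 0.00120 h⁻¹)

In this flask the ratio stands at 1.76 at 15 h, and afterwards target and isomer of the product relax toward 1.52, with a relaxation half-life of 9.57 d by that step alone, both ways together. As target's share, the split is 63.6% and the end point 60.2%. Letting the gap between them decay over 15 d, counted from the start, I reckon a target share of 61.4% for this flask, a ratio of 1.59. The neighbour charged with 0.80 M of starting material shows 1.55 at 40 min and 1.75 at 15 h; the same reckoning, with the split carried over unchanged, gives it 1.59, and it ends with 61.5% target and 38.5% isomer of the product, a ratio of 1.60.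

(The readings are simulated with made-up constants, and the scatter is random.)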